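**Strategy.** Everything rests on making the pyran ring (ring C) of the flavan unit last, by joining the phenolic oxygen on C8a of the pyrogallol-type ring A to C2, the benzylic carbinol carbon that carries catechol ring B. The precursor is an open-chain 1,3,3-triarylpropane-1,2-diol, (S) at the future C2, (R) at C3 and (S) at C4, whose C4 already bears the complete benzyl-protected flavonol. An intramolecular Mitsunobu etherification inverts C2 and so converts the anti diol, obtained by chelation-controlled reduction, into the 2,3-cis-3,4-trans flavan in one stereospecific operation. C4 is set earlier by a rhodium-catalysed asymmetric aryl addition and C3 by dihydroxylation of a temporary 4H-chromene.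

Key step: step 13

Remark: flavan numbering (O1, C2, C3, C4, C4a, C8a; ring A = benzo ring, ring B = 2-aryl ring, ring C = pyran ring) is used for the saturated unit and its open-chain precursors; Fl = 3,7,8-tris(benzyloxy)-2-[3,4-bis(benzyloxy)phenyl]-4-oxo-4H-chromen-5-yl; the target is read as (2R,3R,4S), that is 2,3-cis-3,4-trans; compounds 1, 3, 8, 10 and 13 are taken as commercial.

Step 1
Reactants: 1 1-(2,3,4-trihydroxyphenyl)ethanone
Product: 2 1-[3,4-bis(benzyloxy)-2-hydroxyphenyl]ethanone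
Conditions: BnBr (2.1 equiv), K2CO3, acetone, reflux
Reagents that add atoms: benzyl bromide BrCc1ccccc1
Why: Williamson etherification in which the 2-OH, hydrogen-bonded to the acetyl carbonyl, is the least reactive, so two equivalents of benzyl bromide should alkylate only O3 and O4.

Step 2
Reactants: 2 1-[3,4-bis(benzyloxy)-2-hydroxyphenyl]ethanone; 3 3,4-bis(benzyloxy)benzaldehyde
Product: 4 (E)-1-[3,4-bis(benzyloxy)-2-hydroxyphenyl]-3-[3,4-bis(benzyloxy)phenyl]prop-2-en-1-one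
Conditions: KOH (aq), EtOH–THF, rt
Reagents that add atoms: none
Why: Claisen–Schmidt aldol condensation of the methyl ketone with a non-enolisable aldehyde, which should give the E-chalcone.

Step 3
Reactants: 4 (E)-1-[3,4-bis(benzyloxy)-2-hydroxyphenyl]-3-[3,4-bis(benzyloxy)phenyl]prop-2-en-1-one
Product: 6 7,8-bis(benzyloxy)-2-[3,4-bis(benzyloxy)phenyl]-3-hydroxy-4H-chromen-4-one, via dihydroflavonol 5 (not isolated)
Conditions: H2O2 (30% aq), NaOH (aq), MeOH–THF, 0 °C → rt
Reagents that add atoms: hydrogen peroxide OO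
Why: Algar–Flynn–Oyamada oxidative cyclisation, in which alkaline peroxide oxidises the enone, the 2'-phenoxide closes the pyranone to the dihydroflavonol and further oxidation gives the flavonol; a chalcone without a 6'-substituent should not divert to the aurone.

Step 4
Reactants: 6 7,8-bis(benzyloxy)-2-[3,4-bis(benzyloxy)phenyl]-3-hydroxy-4H-chromen-4-one
Product: 7 3,7,8-tris(benzyloxy)-2-[3,4-bis(benzyloxy)phenyl]-4H-chromen-4-one
Conditions: BnBr, K2CO3, DMF, 60 °C
Reagents that add atoms: benzyl bromide BrCc1ccccc1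
Why: Williamson etherification of the acidic 3-OH, which also removes the 3-hydroxy-4-keto chelating site before the metal-catalysed step.

Step 5
Reactants: 7 3,7,8-tris(benzyloxy)-2-[3,4-bis(benzyloxy)phenyl]-4H-chromen-4-one; 8 N-methoxy-N-methylprop-2-enamide
Product: 9 (E)-3-Fl-N-methoxy-N-methylprop-2-enamide
Conditions: [RhCl2(C5Me5)]2 (2.5 mol %), AgSbF6 (10 mol %), Cu(OAc)2 (2.1 equiv), 1,2-dichloroethane, 100 °C
Reagents that add atoms: none
Why: Ketone-directed oxidative Heck (Fujiwara–Moritani) olefination, in which the C4 carbonyl oxygen guides cationic trivalent rhodium to the peri C5–H (the only C–H within reach of a five-membered rhodacycle) and alkene insertion with β-hydride elimination gives the E-alkene, divalent copper being the terminal oxidant.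

Step 6
Reactants: 9 (E)-3-Fl-N-methoxy-N-methylprop-2-enamide; 10 4-bromo-1,2-bis(benzyloxy)benzene
Product: 12 (E)-1-[3,4-bis(benzyloxy)phenyl]-3-Fl-prop-2-en-1-one, via aryl Grignard reagent 11 (not isolated)
Conditions: 10, Mg, THF, rt; then 9, THF, −20 → 0 °C; aq HCl (1 M) quench
Reagents that add atoms: none
Why: Weinreb ketone synthesis, in which the Grignard reagent adds once to the N-methoxy-N-methylamide to give a stable magnesium chelate that releases the enone only on work-up, while the hindered vinylogous-ester carbonyl of the flavonol should not compete at low temperature.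

Step 7
Reactants: 13 2,3-bis(benzyloxy)benzaldehyde
Product: 15 2,3-bis(benzyloxy)phenol, via aryl formate 14 (not isolated)
Conditions: mCPBA, CH2Cl2, rt; then K2CO3 (cat.), MeOH, rt
Reagents that add atoms: 3-chloroperbenzoic acid O=C(OO)c1cccc(Cl)c1
Why: Dakin-type Baeyer–Villiger oxidation, in which the electron-rich aryl group migrates to oxygen to give the aryl formate, followed by methanolysis to the phenol.

Step 8
Reactants: 15 2,3-bis(benzyloxy)phenol
Product: 16 1,2-bis(benzyloxy)-3-(methoxymethoxy)benzene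
Conditions: MOMCl, i-Pr2NEt, CH2Cl2, 0 °C → rt
Reagents that add atoms: chloromethyl methyl ether COCCl
Why: Acetal (MOM) protection of the phenol, which sets the future O1 apart from the benzyl ethers and provides the directing group for step 9.

Step 9
Reactants: 16 1,2-bis(benzyloxy)-3-(methoxymethoxy)benzene
Product: 18 [3,4-bis(benzyloxy)-2-(methoxymethoxy)phenyl]boronic acid, via aryllithium 17 (not isolated)
Conditions: s-BuLi, TMEDA, THF, −78 °C; B(OiPr)3, −78 °C → rt; AcOH, H2O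
Reagents that add atoms: triisopropyl borate CC(C)OB(OC(C)C)OC(C)C; water O
Why: Directed ortho-metalation, in which the MOM ether directs lithiation to its only free ortho position, followed by borylation and hydrolysis; the low temperature should suppress deprotonation of the benzyl ethers.

Step 10
Reactants: 12 (E)-1-[3,4-bis(benzyloxy)phenyl]-3-Fl-prop-2-en-1-one; 18 [3,4-bis(benzyloxy)-2-(methoxymethoxy)phenyl]boronic acid
Product: 21 (4S)-7,8-bis(benzyloxy)-2-[3,4-bis(benzyloxy)phenyl]-4-Fl-4H-chromene, via MOM-protected ketone 19 (not isolated), via phenol ketone 20 (not isolated)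
Conditions: 18 (2.5 equiv), [RhCl(C2H4)2]2 (2.5 mol %), (1S,4S)-2,5-diphenylbicyclo[2.2.2]octa-2,5-diene (5.5 mol %), KOH (0.5 equiv), dioxane–H2O (10:1), 40 °C; then p-TsOH·H2O, MeOH, 50 °C; then toluene, 80 °C
Reagents that add atoms: none
Why: Hayashi–Miyaura asymmetric 1,4-addition, in which the aryl complex of monovalent rhodium bound to the chiral diene inserts the enone on the Si face of its β-carbon and so sets C4 as (S) (the (S,S)-diene is the enantiomer expected from the usual binding model to give this sense, its antipode being used otherwise), after which acid removes the MOM group and the freed phenol condenses with the ketone (hemiketal, loss of water) to a 4H-chromene that places C4 next to an enol-ether double bond for step 11.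

Step 11
Reactants: 21 (4S)-7,8-bis(benzyloxy)-2-[3,4-bis(benzyloxy)phenyl]-4-Fl-4H-chromene
Product: 23 (2R,3S)-1-[3,4-bis(benzyloxy)phenyl]-3-[3,4-bis(benzyloxy)-2-hydroxyphenyl]-2-hydroxy-3-Fl-propan-1-one, via cis-diol hemiketal 22 (not isolated)
Conditions: OsO4 (2 mol %), NMO (1.5 equiv), acetone–THF–H2O, 0 °C → rt
Reagents that add atoms: N-methylmorpholine N-oxide C[N+]1([O-])CCOCC1 (terminal source of both oxygen atoms); osmium tetroxide O=[Os](=O)(=O)=O (catalytic carrier)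
Why: Upjohn syn-dihydroxylation of the electron-rich enol-ether double bond C2=C3, the only reactive alkene, in which osmium adds on the face anti to the bulky C4 substituent and so sets C3 as (R) with its oxygen trans to the C4 aryl group; the 2-hydroxy hemiketal 22 is the ring tautomer of the α-hydroxy ketone 23, which is drawn open-chain.

Step 12
Reactants: 23 (2R,3S)-1-[3,4-bis(benzyloxy)phenyl]-3-[3,4-bis(benzyloxy)-2-hydroxyphenyl]-2-hydroxy-3-Fl-propan-1-one
Product: 24 (1S,2R,3S)-1-[3,4-bis(benzyloxy)phenyl]-3-[3,4-bis(benzyloxy)-2-hydroxyphenyl]-3-Fl-propane-1,2-diol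
Conditions: Zn(BH4)2, Et2O–THF, −30 → 0 °C; H2O
Reagents that add atoms: none
Why: Chelation-controlled (Cram-chelate) hydride reduction, in which zinc bridges the C3 hydroxyl and the C2 carbonyl of the open-chain tautomer and hydride enters anti to the diarylmethyl group on C3, which should set C2 as (S) and give the anti (erythro) diol; the vinylogous-ester carbonyl of the flavonol should stay intact.

Step 13
Reactants: 24 (1S,2R,3S)-1-[3,4-bis(benzyloxy)phenyl]-3-[3,4-bis(benzyloxy)-2-hydroxyphenyl]-3-Fl-propane-1,2-diol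
Product: 26 (2R,3R,4S)-7,8-bis(benzyloxy)-2-[3,4-bis(benzyloxy)phenyl]-4-Fl-chroman-3-ol, via oxyphosphonium phenoxide 25 (not isolated)
Conditions: PPh3, DIAD, THF, 0 °C → rt
Reagents that add atoms: none
Why: Mitsunobu cycloetherification: the PPh3–DIAD betaine is protonated by the ring A phenol on C8a (the only acidic OH) and turns the benzylic C2 carbinol into the alkoxyphosphonium ion 25, which the phenoxide displaces from the rear with loss of Ph3PO. The closest known reaction type is the Mitsunobu ring closure of 1-aryl-3-(2-hydroxyaryl)propane-1,2-diols to flavan-3-ols. Ring C closes in the 6-exo-tet mode through the new O1–C2 bond. The new stereocentre C2 (R) is controlled by stereospecific inversion of the (S)-carbinol set in step 12, so that the anti diol becomes the 2,3-cis flavan while C3 and C4 are not touched. The step needs attack at C2 in preference to C3 (which would lead to a dihydrobenzofuran or an epoxide) and SN2 displacement in preference to ionisation of the electron-rich benzylic centre; the first should follow from the greater reactivity of the benzylic carbinol and the crowding of the C3 hydroxyl beside the diarylmethine, the second from the phenoxide held five atoms away in a non-polar solvent at 0 °C.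

Step 14
Reactants: 26 (2R,3R,4S)-7,8-bis(benzyloxy)-2-[3,4-bis(benzyloxy)phenyl]-4-Fl-chroman-3-ol
Product: 27 2-(3,4-dihydroxyphenyl)-5-[(2R,3R,4S)-2-(3,4-dihydroxyphenyl)-3,7,8-trihydroxychroman-4-yl]-3,7,8-trihydroxy-4H-chromen-4-one
Conditions: H2 (1 atm), Pd(OH)2/C, THF–MeOH, rt
Reagents that add atoms: none
Why: Catalytic hydrogenolysis of the nine benzyl ethers under neutral conditions, which should leave the flavonol double bond, the benzylic O1–C2 ether and the three stereocentres untouched, as is usual for benzylated flavan-3-ols.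

**Compound list**

1 | 1-(2,3,4-trihydroxyphenyl)ethanone | CC(=O)c1ccc(O)c(O)c1O | starting material
2 | 1-[3,4-bis(benzyloxy)-2-hydroxyphenyl]ethanone | CC(=O)c1ccc(OCc2ccccc2)c(OCc2ccccc2)c1O | intermediate
3 | 3,4-bis(benzyloxy)benzaldehyde | O=Cc1ccc(OCc2ccccc2)c(OCc2ccccc2)c1 | starting material
4 | (E)-1-[3,4-bis(benzyloxy)-2-hydroxyphenyl]-3-[3,4-bis(benzyloxy)phenyl]prop-2-en-1-one | O=C(/C=C/c1ccc(OCc2ccccc2)c(OCc2ccccc2)c1)c1ccc(OCc2ccccc2)c(OCc2ccccc2)c1O | intermediate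
5 | 7,8-bis(benzyloxy)-2-[3,4-bis(benzyloxy)phenyl]-3-hydroxychroman-4-one (racemic trans dihydroflavonol) | O=C1c2ccc(OCc3ccccc3)c(OCc3ccccc3)c2OC(c2ccc(OCc3ccccc3)c(OCc3ccccc3)c2)C1O | intermediate
6 | 7,8-bis(benzyloxy)-2-[3,4-bis(benzyloxy)phenyl]-3-hydroxy-4H-chromen-4-one | O=c1c(O)c(-c3ccc(OCc4ccccc4)c(OCc4ccccc4)c3)oc2c(OCc3ccccc3)c(OCc3ccccc3)ccc12 | intermediate
7 | 3,7,8-tris(benzyloxy)-2-[3,4-bis(benzyloxy)phenyl]-4H-chromen-4-one | O=c1c(OCc3ccccc3)c(-c3ccc(OCc4ccccc4)c(OCc4ccccc4)c3)oc2c(OCc3ccccc3)c(OCc3ccccc3)ccc12 | intermediate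
8 | N-methoxy-N-methylprop-2-enamide | C=CC(=O)N(C)OC | starting material
9 | (E)-3-Fl-N-methoxy-N-methylprop-2-enamide | O=c1c(OCc3ccccc3)c(-c3ccc(OCc4ccccc4)c(OCc4ccccc4)c3)oc2c(OCc3ccccc3)c(OCc3ccccc3)cc(/C=C/C(=O)N(C)OC)c12 | intermediate
10 | 4-bromo-1,2-bis(benzyloxy)benzene | Brc1ccc(OCc2ccccc2)c(OCc2ccccc2)c1 | starting material
11 | [3,4-bis(benzyloxy)phenyl]magnesium bromide | Br[Mg]c1ccc(OCc2ccccc2)c(OCc2ccccc2)c1 | intermediate
12 | (E)-1-[3,4-bis(benzyloxy)phenyl]-3-Fl-prop-2-en-1-one | O=c1c(OCc3ccccc3)c(-c3ccc(OCc4ccccc4)c(OCc4ccccc4)c3)oc2c(OCc3ccccc3)c(OCc3ccccc3)cc(/C=C/C(=O)c3ccc(OCc4ccccc4)c(OCc4ccccc4)c3)c12 | intermediate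
13 | 2,3-bis(benzyloxy)benzaldehyde | O=Cc1cccc(OCc2ccccc2)c1OCc1ccccc1 | starting material
14 | 2,3-bis(benzyloxy)phenyl formate | O=COc1cccc(OCc2ccccc2)c1OCc1ccccc1 | intermediate
15 | 2,3-bis(benzyloxy)phenol | Oc1cccc(OCc2ccccc2)c1OCc1ccccc1 | intermediate
16 | 1,2-bis(benzyloxy)-3-(methoxymethoxy)benzene | COCOc1cccc(OCc2ccccc2)c1OCc1ccccc1 | intermediate
17 | [3,4-bis(benzyloxy)-2-(methoxymethoxy)phenyl]lithium | [Li]c1ccc(OCc2ccccc2)c(OCc2ccccc2)c1OCOC | intermediate
18 | [3,4-bis(benzyloxy)-2-(methoxymethoxy)phenyl]boronic acid | OB(O)c1ccc(OCc2ccccc2)c(OCc2ccccc2)c1OCOC | intermediate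
19 | (3S)-1-[3,4-bis(benzyloxy)phenyl]-3-[3,4-bis(benzyloxy)-2-(methoxymethoxy)phenyl]-3-Fl-propan-1-one | O=c1c(OCc3ccccc3)c(-c3ccc(OCc4ccccc4)c(OCc4ccccc4)c3)oc2c(OCc3ccccc3)c(OCc3ccccc3)cc([C@@H](c3ccc(OCc4ccccc4)c(OCc4ccccc4)c3OCOC)CC(=O)c3ccc(OCc4ccccc4)c(OCc4ccccc4)c3)c12 | intermediate
20 | (3S)-1-[3,4-bis(benzyloxy)phenyl]-3-[3,4-bis(benzyloxy)-2-hydroxyphenyl]-3-Fl-propan-1-one | O=c1c(OCc3ccccc3)c(-c3ccc(OCc4ccccc4)c(OCc4ccccc4)c3)oc2c(OCc3ccccc3)c(OCc3ccccc3)cc([C@@H](c3ccc(OCc4ccccc4)c(OCc4ccccc4)c3O)CC(=O)c3ccc(OCc4ccccc4)c(OCc4ccccc4)c3)c12 | intermediate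
21 | (4S)-7,8-bis(benzyloxy)-2-[3,4-bis(benzyloxy)phenyl]-4-Fl-4H-chromene | O=c1c(OCc3ccccc3)c(-c3ccc(OCc4ccccc4)c(OCc4ccccc4)c3)oc2c(OCc3ccccc3)c(OCc3ccccc3)cc([C@H]3c4ccc(OCc5ccccc5)c(OCc5ccccc5)c4OC(c4ccc(OCc5ccccc5)c(OCc5ccccc5)c4)=C3)c12 | intermediate
22 | (2S,3R,4S)-7,8-bis(benzyloxy)-2-[3,4-bis(benzyloxy)phenyl]-4-Fl-chromane-2,3-diol | O=c1c(OCc3ccccc3)c(-c3ccc(OCc4ccccc4)c(OCc4ccccc4)c3)oc2c(OCc3ccccc3)c(OCc3ccccc3)cc([C@H]3c4ccc(OCc5ccccc5)c(OCc5ccccc5)c4O[C@@](O)(c4ccc(OCc5ccccc5)c(OCc5ccccc5)c4)[C@@H]3O)c12 | intermediate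
23 | (2R,3S)-1-[3,4-bis(benzyloxy)phenyl]-3-[3,4-bis(benzyloxy)-2-hydroxyphenyl]-2-hydroxy-3-Fl-propan-1-one | O=c1c(OCc3ccccc3)c(-c3ccc(OCc4ccccc4)c(OCc4ccccc4)c3)oc2c(OCc3ccccc3)c(OCc3ccccc3)cc([C@@H](c3ccc(OCc4ccccc4)c(OCc4ccccc4)c3O)[C@@H](O)C(=O)c3ccc(OCc4ccccc4)c(OCc4ccccc4)c3)c12 | intermediate
24 | (1S,2R,3S)-1-[3,4-bis(benzyloxy)phenyl]-3-[3,4-bis(benzyloxy)-2-hydroxyphenyl]-3-Fl-propane-1,2-diol | O=c1c(OCc3ccccc3)c(-c3ccc(OCc4ccccc4)c(OCc4ccccc4)c3)oc2c(OCc3ccccc3)c(OCc3ccccc3)cc([C@@H](c3ccc(OCc4ccccc4)c(OCc4ccccc4)c3O)[C@@H](O)[C@@H](O)c3ccc(OCc4ccccc4)c(OCc4ccccc4)c3)c12 | intermediate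
25 | C1-O-triphenylphosphonium phenoxide betaine of 24 | O=c1c(OCc3ccccc3)c(-c3ccc(OCc4ccccc4)c(OCc4ccccc4)c3)oc2c(OCc3ccccc3)c(OCc3ccccc3)cc([C@@H](c3ccc(OCc4ccccc4)c(OCc4ccccc4)c3[O-])[C@@H](O)[C@@H](O[P+](c3ccccc3)(c3ccccc3)c3ccccc3)c3ccc(OCc4ccccc4)c(OCc4ccccc4)c3)c12 | intermediate
26 | (2R,3R,4S)-7,8-bis(benzyloxy)-2-[3,4-bis(benzyloxy)phenyl]-4-Fl-chroman-3-ol | O=c1c(OCc3ccccc3)c(-c3ccc(OCc4ccccc4)c(OCc4ccccc4)c3)oc2c(OCc3ccccc3)c(OCc3ccccc3)cc([C@H]3c4ccc(OCc5ccccc5)c(OCc5ccccc5)c4O[C@H](c4ccc(OCc5ccccc5)c(OCc5ccccc5)c4)[C@@H]3O)c12 | intermediate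
27 | 2-(3,4-dihydroxyphenyl)-5-[(2R,3R,4S)-2-(3,4-dihydroxyphenyl)-3,7,8-trihydroxychroman-4-yl]-3,7,8-trihydroxy-4H-chromen-4-one | O=c1c(O)c(-c2ccc(O)c(O)c2)oc2c(O)c(O)cc([C@H]3c4ccc(O)c(O)c4O[C@H](c4ccc(O)c(O)c4)[C@@H]3O)c12 | target

**Totals.** Total step count: 14. Longest linear sequence: 11 steps (steps 1–6 and 10–14); steps 7–9 form the side branch to boronic acid 18.

**Steps most likely to fail**

1. Step 13 (key step). What may go wrong: ionisation of the electron-rich benzylic oxyphosphonium ion before the phenoxide arrives (loss of the inversion and drift toward the 2,3-trans epimer), or capture by the neighbouring C3 hydroxyl (epoxide formation). The fallback sets out from 24 and comes back at 26; it replaces phosphonium activation by an orthoester closure in which C2 stays bridged by the C3 oxygen. Condensation of 24 with HC(OEt)3 (PPTS cat., CH2Cl2) should give the cyclic orthoformate F1. Further PPTS in 1,2-dichloroethane at 60 °C should ionise it to the cis-fused 1,3-dioxolan-2-ylium ion, which the C8a phenol opens at the benzylic carbon with inversion to give the 2,3-cis flavan 3-O-formate F2. K2CO3 in MeOH then removes the formyl group to give 26.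

2. Step 10. What may go wrong: slow aryl transfer and insertion with two ortho-substituted partners, so that protodeboronation of 18 wins, or weak enantioface discrimination on the twisted enone. The fallback sets out from 7 and 17 and comes back at 19; it uses auxiliary-controlled conjugate addition. Olefination of 7 under the conditions of step 5 with (S)-3-acryloyl-4-phenyloxazolidin-2-one F3 should give the E-enoyl imide F4. The aryl cuprate made from aryllithium 17 (MgBr2·OEt2, then CuBr·SMe2, THF, −40 °C) should add to the magnesium-chelated s-cis imide anti to the auxiliary phenyl group, that is to the Si face of the β-carbon, to give the (3S)-imide F5. MeNH(OMe)·HCl with AlMe3 converts this into the Weinreb amide F6 with release of the auxiliary, and Grignard reagent 11 (as in step 6) turns it into 19, which the acid stage of step 10 carries on to 21.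

3. Step 5. What may go wrong: sluggish cyclometalation at the crowded peri position, sequestration of the catalyst by the polyether substrate, or loss of benzyl groups at 100 °C. The fallback sets out from 8 together with a new starting material and comes back at 9; it builds ring A of the flavonol with bromine at the future C5 and attaches the side chain by a Heck reaction. 5-Bromobenzene-1,2,3-triol F7 is benzylated (BnBr, K2CO3) to the tribenzyl ether F8. Magnesiation between Br and OBn (TMPMgCl·LiCl, THF, −20 °C) and acylation with 2-(benzyloxy)-N-methoxy-N-methylacetamide should give the aryl ketone F9. MgBr2·OEt2 cleaves only the benzyl ether ortho to the carbonyl to give the 2'-phenol F10. Baker–Venkataraman-type C-acylation (LiN(SiMe3)2, 3,4-bis(benzyloxy)benzoyl chloride) gives the 1,3-diketone F11, which p-TsOH in toluene cyclodehydrates to the 5-bromoflavonol F12. Heck coupling with 8 (Pd(OAc)2, P(o-tol)3, Et3N, DMF, 100 °C) then gives 9.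

**Further compounds**

F1 | step 13 | cyclic orthoformate (2-ethoxy-1,3-dioxolane) of the 1,2-diol of 24 | O=c1c(OCc3ccccc3)c(-c3ccc(OCc4ccccc4)c(OCc4ccccc4)c3)oc2c(OCc3ccccc3)c(OCc3ccccc3)cc([C@@H](c3ccc(OCc4ccccc4)c(OCc4ccccc4)c3O)[C@H]3OC(OCC)O[C@H]3c3ccc(OCc4ccccc4)c(OCc4ccccc4)c3)c12
F2 | step 13 | (2R,3R,4S)-7,8-bis(benzyloxy)-2-[3,4-bis(benzyloxy)phenyl]-4-Fl-chroman-3-yl formate | O=c1c(OCc3ccccc3)c(-c3ccc(OCc4ccccc4)c(OCc4ccccc4)c3)oc2c(OCc3ccccc3)c(OCc3ccccc3)cc([C@H]3c4ccc(OCc5ccccc5)c(OCc5ccccc5)c4O[C@H](c4ccc(OCc5ccccc5)c(OCc5ccccc5)c4)[C@@H]3OC=O)c12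
F3 | step 10 | (S)-3-acryloyl-4-phenyloxazolidin-2-one | C=CC(=O)N1[C@@H](c2ccccc2)COC1=O
F4 | step 10 | (S)-3-[(E)-3-Fl-prop-2-enoyl]-4-phenyloxazolidin-2-one | O=c1c(OCc3ccccc3)c(-c3ccc(OCc4ccccc4)c(OCc4ccccc4)c3)oc2c(OCc3ccccc3)c(OCc3ccccc3)cc(/C=C/C(=O)N3[C@@H](c4ccccc4)COC3=O)c12
F5 | step 10 | (S)-3-{(3S)-3-[3,4-bis(benzyloxy)-2-(methoxymethoxy)phenyl]-3-Fl-propanoyl}-4-phenyloxazolidin-2-one | O=c1c(OCc3ccccc3)c(-c3ccc(OCc4ccccc4)c(OCc4ccccc4)c3)oc2c(OCc3ccccc3)c(OCc3ccccc3)cc([C@@H](c3ccc(OCc4ccccc4)c(OCc4ccccc4)c3OCOC)CC(=O)N3[C@@H](c4ccccc4)COC3=O)c12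
F6 | step 10 | (3S)-3-[3,4-bis(benzyloxy)-2-(methoxymethoxy)phenyl]-3-Fl-N-methoxy-N-methylpropanamide | O=c1c(OCc3ccccc3)c(-c3ccc(OCc4ccccc4)c(OCc4ccccc4)c3)oc2c(OCc3ccccc3)c(OCc3ccccc3)cc([C@@H](c3ccc(OCc4ccccc4)c(OCc4ccccc4)c3OCOC)CC(=O)N(C)OC)c12
F7 | step 5 | 5-bromobenzene-1,2,3-triol | Oc1cc(Br)cc(O)c1O
F8 | step 5 | 1,2,3-tris(benzyloxy)-5-bromobenzene | Brc1cc(OCc2ccccc2)c(OCc2ccccc2)c(OCc2ccccc2)c1
F9 | step 5 | 2-(benzyloxy)-1-[2,3,4-tris(benzyloxy)-6-bromophenyl]ethanone | O=C(COCc1ccccc1)c1c(Br)cc(OCc2ccccc2)c(OCc2ccccc2)c1OCc1ccccc1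
F10 | step 5 | 2-(benzyloxy)-1-[3,4-bis(benzyloxy)-6-bromo-2-hydroxyphenyl]ethanone | O=C(COCc1ccccc1)c1c(Br)cc(OCc2ccccc2)c(OCc2ccccc2)c1O
F11 | step 5 | 2-(benzyloxy)-1-[3,4-bis(benzyloxy)-6-bromo-2-hydroxyphenyl]-3-[3,4-bis(benzyloxy)phenyl]propane-1,3-dione | O=C(c1ccc(OCc2ccccc2)c(OCc2ccccc2)c1)C(OCc1ccccc1)C(=O)c1c(Br)cc(OCc2ccccc2)c(OCc2ccccc2)c1O
F12 | step 5 | 3,7,8-tris(benzyloxy)-2-[3,4-bis(benzyloxy)phenyl]-5-bromo-4H-chromen-4-one | O=c1c(OCc3ccccc3)c(-c3ccc(OCc4ccccc4)c(OCc4ccccc4)c3)oc2c(OCc3ccccc3)c(OCc3ccccc3)cc(Br)c12
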